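**Plan**

- The retrosynthesis cuts two bonds: first the C4–C5 bond of the icosanoyl chain (key cut), then the acyl C–O bond of a glutaric half-ester.
- C4 and C5 are both plain CH2 carbons in the unbranched, heteroatom-free run C2–C20. The ester carbonyl C1 lies three bonds from C4, and the phenyl ring is insulated by the O–CH2–CH2 spacer. Each carbon can therefore be carried as a CO2H group and released as a primary, unstabilised radical.
- Forward: glutaric anhydride is opened by 2-phenylethanol, so the ester of the target is in place from the start. Mixed Kolbe electrolysis of this half-ester with heptadecanoic acid then joins C4 to C5 with loss of two CO2.
- The two CO2H groups are the only helpers and leave as CO2 in the bond-forming event itself. No protecting group is used and no ring is formed.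
- Stereochemistry: the target has no stereocentre and no stereogenic double bond. Remark: "single enantiomer" is taken to mean the achiral compound as drawn, so no step has to control configuration.

Key step: step 2

**Route**

Step 1
Reactants: 1 glutaric anhydride; 2 2-phenylethanol
Product: 3 5-oxo-5-(2-phenylethoxy)pentanoic acid (mono-2-phenylethyl glutarate)
Conditions: DMAP (5 mol %), toluene, 90 °C
Reagents that add atoms: none
Why: Alcoholysis (nucleophilic ring-opening) of a cyclic anhydride by a primary alcohol should stop cleanly at the half-ester, because the carboxylic acid set free is not an acylating agent; the acid 3 can be freed from neutral material by bicarbonate extraction and re-acidification.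

Step 2
Reactants: 3 5-oxo-5-(2-phenylethoxy)pentanoic acid; 4 heptadecanoic acid
Product: 7 2-phenylethyl icosanoate (phenethyl icosanoate), via hexadecyl radical 5 (not isolated), via 4-oxo-4-(2-phenylethoxy)butyl radical 6 (not isolated)
Conditions: 3 (4 equiv), 4 (1 equiv), KOH (10 mol % of total acid), MeOH, Pt anode / Pt cathode, undivided cell, ca. 0.2 A cm⁻², 45–50 °C, stopped while the electrolyte is still weakly acidic
Reagents that add atoms: none
Why: At the platinum anode the carboxylates of 3 and 4 form the adsorbed layer, each is oxidised by one electron and loses CO2, and the primary radicals 5 and 6, generated side by side at high surface concentration, combine to form the C4–C5 bond of the icosanoyl chain, while protons are reduced to H2 at the cathode and thereby regenerate the carboxylate. The closest known reaction type is the mixed (crossed) Kolbe electrolysis of a fatty acid with a half-ester of a dicarboxylic acid, the classical chain extension of fatty acids. No ring is closed and no stereocentre is formed, so neither a mode of closure nor a controlling element arises. The step needs cross- over homo-coupling, which is secured statistically by the excess of the cheap half-ester 3, so that most radicals 5 should meet a radical 6; the homodimers dotriacontane (no ester) and bis(2-phenylethyl) octanedioate (two esters) bracket the mono-ester 7 in polarity and should separate on silica. It also needs radical coupling to outrun further oxidation to cations (Hofer–Moest pathway), which is secured by both radicals being primary and unstabilised, with the ester carbonyl three bonds away from the radical carbon C4, and by smooth Pt, high current density and a weakly acidic electrolyte. The phenethyl ester and the isolated phenyl ring should survive because the bulk stays acidic as long as free acid remains (no methoxide builds up, so no ester exchange) and the carboxylate layer keeps the arene from the anode.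

**Compound list**

1 | glutaric anhydride (oxane-2,6-dione) | O=C1CCCC(=O)O1 | starting material
2 | 2-phenylethanol | OCCc1ccccc1 | starting material
3 | 5-oxo-5-(2-phenylethoxy)pentanoic acid (mono-2-phenylethyl glutarate) | OC(=O)CCCC(=O)OCCc1ccccc1 | intermediate
4 | heptadecanoic acid | CCCCCCCCCCCCCCCCC(=O)O | starting material
5 | hexadecyl radical | CCCCCCCCCCCCCCC[CH2] | intermediate
6 | 4-oxo-4-(2-phenylethoxy)butyl radical | [CH2]CCC(=O)OCCc1ccccc1 | intermediate
7 | 2-phenylethyl icosanoate (phenethyl icosanoate) | CCCCCCCCCCCCCCCCCCCC(=O)OCCc1ccccc1 | target

**Summary**

Total step count: 2
Longest linear sequence: 2 steps (1 → 3 → 7; heptadecanoic acid 4 enters in step 2)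

**Steps most likely to fail**

The route has only two steps, so both are ranked.

1. Step 2 (key step). Four processes may limit it:
   - statistical homo-coupling of each radical;
   - coating of the anode by the waxy, methanol-insoluble products, with rising cell voltage;
   - over-oxidation of the radicals to cations, which end as methyl ethers and alkenes;
   - ester exchange with methanol if the electrolyte turns alkaline near the cathode.

   The fallback forms the same C4–C5 bond by a polar, copper-catalysed alkyl–alkyl coupling instead of a radical–radical coupling. It sets out from 2 and comes back to the route at 7. Compound 2 is acylated with 4-bromobutanoyl chloride (pyridine, CH2Cl2, 0 °C) to give 2-phenylethyl 4-bromobutanoate F1. Separately, commercial 1-bromohexadecane is converted with Mg in THF into hexadecylmagnesium bromide F2. F2 is added slowly to F1 in THF–NMP with Li2CuCl4 (3 mol %) at −10 to 0 °C. Under these conditions substitution of the primary bromide at copper should outrun addition of the Grignard reagent to the ester, giving 7 directly.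

2. Step 1. Ring-opening may be incomplete, or the half-ester may exchange on prolonged heating into diester and glutaric acid. Glutaric acid would enter the electrolysis as a diacid and give oligomeric coupling products. The fallback differentiates the two carboxyl groups by a protecting group instead of by anhydride opening. It sets out from 2 and comes back to the route at 3. Compound 2 is esterified with commercial 5-tert-butoxy-5-oxopentanoic acid (DCC, DMAP cat., CH2Cl2, 0 °C to rt; Steglich esterification) to give tert-butyl 2-phenylethyl pentanedioate F3. The tert-butyl ester is then cleaved with TFA in CH2Cl2 at rt, which should leave the primary phenethyl ester untouched and give 3.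

**Further compounds**

F1 | step 2 | 2-phenylethyl 4-bromobutanoate | BrCCCC(=O)OCCc1ccccc1
F2 | step 2 | hexadecylmagnesium bromide | CCCCCCCCCCCCCCCC[Mg]Br
F3 | step 1 | tert-butyl 2-phenylethyl pentanedioate | CC(C)(C)OC(=O)CCCC(=O)OCCc1ccccc1
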